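Where a molecule is lost by meeting another of its own kind, the reciprocal of the fraction left climbs by the same step each hour, the second-order straight line you know from step growth, and that step goes with the charge. Try this, as my own reckoning, on the starting material in these flasks.

common to all: starting material 0.020 M

| charge | partner | second substrate | remark | time |
|---|---|---|---|---|
| south-east | 10 mM | 0.048 M | run made earlier |  |
| east | 10 mM | 0.055 M | run made earlier |  |
| north-east | 10 mM | 0.071 M | run made earlier |  |
| Monday's | 10.0 mM | 0.0800 M |  | 5.0 h |
| Tuesday's | 10.0 mM | 0.0400 M |  | 5.0 h |

| run | time / h | target / % | starting material / % | over-reaction product / % |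
|---|---|---|---|---|
| south-east | 0.667 | 13 | 76 | 0 |
| south-east | 1.33 | 8 | 68 | 4 |
| south-east | 2.00 | 5 | 65 | 2 |
| south-east | 3.00 | 4 | 57 | 5 |
| south-east | 4.00 | 2 | 51 | 4 |
| east | 0.250 | 11 | 83 | 1 |
| east | 0.500 | 12 | 82 | 0 |
| east | 1.00 | 10 | 75 | 3 |
| east | 2.00 | 7 | 63 | 5 |
| east | 4.00 | 2 | 52 | 5 |
| north-east | 0.250 | 7 | 87 | 0 |
| north-east | 0.500 | 9 | 80 | 1 |
| north-east | 1.00 | 7 | 77 | 3 |
| north-east | 2.00 | 4 | 67 | 1 |
| north-east | 4.00 | 3 | 50 | 2 |

(standard deviation of a reading: 1.5 percentage points)

- the numbers in the tables scatter by 1.5 percentage points (one standard deviation)

1. which of these there is most of at the end, counted by the starting material in it, Monday's (over-reaction product / target / starting material)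
2. which of these there is most of at the end, counted by the starting material in it, Tuesday's (over-reaction product / target / starting material)
3. final amount of the leader among these, as a percentage of the starting material charged, in Monday's
4. final amount of the leader among these, as a percentage of the starting material charged, in Tuesday's

Monday's looks nearly like the north-east run, with second substrate at 0.0800 M against 0.071 M, but it ends 1.00 h later than that run's last reading. Solve the north-east run at both ends. Late on, its fraction of starting material reads 77 % at 1.00 h and 50 % at 4.00 h, so the reciprocal rises by 0.234 h⁻¹; I call this hourly rise of the reciprocal of the fraction left the climb. Early on, that line run back to time zero gives a reciprocal of 1.06, not one, and I read this offset as the quick first loss. Joined, the fraction left is one over the offset plus climb times time.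

The extra hour adds 0.234 to the reciprocal, more than the 0.0769 between the last readings of the north-east and east runs. So I let second substrate drop out and give Tuesday's, at 0.0400 M, just below the south-east run's 0.048 M, the same line as Monday's. By my reckoning that leaves 44.8 % of the starting material at 5.0 h in each, and with target at 3 % and over-reaction product at 2 % in the north-east run's last reading, I put starting material in the lead.

The forecast also names starting material for both flasks, with 46 % (41 % to 51 %) on Monday's and 46 % (40 % to 52 %) on Tuesday's, slightly above my figure. Its ground is that for starting material “its loss looks essentially independent of that concentration”.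

The flask gives starting material as leader in both: 46.0 % on Monday's, with over-reaction product at 2.87 % and target at 1.23 %, and 45.6 % on Tuesday's, with 5.01 % and 2.57 %.

    2 starting material → homo dimer (k = 0.0980 L mol⁻¹ min⁻¹)
    starting material → decomposition product (k = 1.20 × 10⁻⁵ min⁻¹)
    starting material + partner ⇌ target (K = 160 L mol⁻¹, k = 1.40 L mol⁻¹ min⁻¹)
    second substrate + partner ⇌ second product (K = 1200 L mol⁻¹, k = 1.30 L mol⁻¹ min⁻¹)
    target → over-reaction product (k = 0.00250 min⁻¹)

Monday's own climb from 2.50 h to 5.00 h is 0.220 h⁻¹, against the 0.234 h⁻¹ read from the north-east run, and by the end homo dimer holds 49.7 % of the starting material charged, each counting as two. Now take a neighbour like Monday's but with 0.080 M of starting material, 4.00 times Monday's charge of it, so that partner stands at 0.125 equiv. Scaling the climb by that factor and keeping the offset as an assumption gives 17.4 % left at 5.0 h. That neighbour flask holds 18.2 % of its starting material at the end.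

The numbers in the tables come from a simulation for an exercise, and the scatter is random.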